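The runs come from a simulation for substances that don't exist; the scatter is artificial.

At equal time the percent of the J charged held steady as J went up: at 25.0 min, L stood at 10.2% in beta and 9.8% in zeta, and G at 7.6% and 6.9%, with a scatter of 0.5 percentage points.

| setting | beta | alpha | zeta | grey | red |
|---|---|---|---|---|---|
| J | 0.40 M | 0.79 M | 1.1 M | 0.50 M | 1.5 M |
| D | 1.8 M | 1.8 M | 1.8 M | 1.80 M | 1.80 M |
| remark | run made earlier | run made earlier | run made earlier |  |  |
| time |  |  |  | 6.0 min | 25 min |

| run | time / min | L / % | G / % |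
|---|---|---|---|
| beta | 2.00 | 1.1 | 0 |
| beta | 4.00 | 3.6 | 0.4 |
| beta | 8.00 | 5.7 | 1.1 |
| beta | 12.0 | 7.1 | 2.2 |
| beta | 25.0 | 10.2 | 7.6 |
| alpha | 5.00 | 4.5 | 0.5 |
| alpha | 10.0 | 6.8 | 1.4 |
| alpha | 15.0 | 8.0 | 2.8 |
| alpha | 20.0 | 9.2 | 5.3 |
| alpha | 25.0 | 9.8 | 7.3 |
| zeta | 2.00 | 1.8 | 0 |
| zeta | 6.00 | 4.6 | 0 |
| zeta | 12.0 | 7.3 | 1.8 |
| zeta | 20.0 | 9.1 | 4.2 |
| zeta | 25.0 | 9.8 | 6.9 |

(each reading ± 0.5 percentage points)

1. the flask that ends with the higher share of L in all that became L or G or Z, or "neither" when 2 percentage points or less lies between them (grey / red / neither)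
2. share of L in all that became L or G or Z, grey
3. share of L in all that became L or G or Z, red

- in percentages every species weighs as the J in it: one E counts as two
- steps under discussion: D + X -> G; 2 J -> E; J + D -> L; D + L -> Z; D + L -> G; J + D -> X

So the step in which two J meet does not show in these readings. J cancels from the percentages, and the concentration I reckoned with is that of D. I built grey and red up step by step.

With J + D into L as the main step and nothing else, the share of L is 100%. Adding D + L into G makes the loss of L pseudo-first-order, with a loss rate of L at 1.80 M of D, and x is this rate times the time. The share is then (1 − e^(−x))/x, and G over L is close to x/2 + x·x/12.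

The pooled readings at 25.0 min give G over L as 0.732, so x is 1.22 and the rate reads 0.0487 min⁻¹. That is a half-life of L of 14.2 min, longer than grey's time and shorter than red's. By this reading I reckoned for grey an x of 0.292 and a share of 86.7%, and for red a share of 57.9%.

Then the rest: G reached by way of X is already inside a rate read from G, but Z was never read, and any Z adds to the denominator, so I took both shares as high.

The forecast said grey, with 87% (81% to 93%) for grey and 60% (55% to 65%) for red, above my red, in the words “Grey is clearly higher”.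

    D + X → G (k = 9.00 × 10⁻⁵ M⁻¹ s⁻¹)
    2 J → E (k = 1.00 × 10⁻⁶ M⁻¹ s⁻¹)
    J + D → L (k = 8.60 × 10⁻⁵ M⁻¹ s⁻¹)
    D + L → Z (k = 1.30 × 10⁻⁴ M⁻¹ s⁻¹)
    D + L → G (k = 3.60 × 10⁻⁴ M⁻¹ s⁻¹)
    J + D → X (k = 7.10 × 10⁻⁵ M⁻¹ s⁻¹)

Grey gave 83.7% and red 54.2%, so grey ended higher, and my shares stood 3.0 points and 3.7 points above them. In grey the half-life of L by D + L into G was 18 min at 2.90 min, longer than the 6.0 min of the flask. In red the same half-life, with D as charged, was 18 min, shorter than its 25 min. Grey read at 1.5 min, a quarter of its time, has a share by my rate of 96.4%, and that flask stood at 95.6%.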